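The data were generated by integration with constants of no real substance; scatter was added.

A product curve that lies flat and then rises tempts me to read a threshold, something to be used up first, but a flat start can also come from a product that needs two things that both begin at nothing.

| setting | beta | maple | larch |
|---|---|---|---|
| substrate | 0.11 M | 0.11 M | 0.11 M |
| partner | 0.165 M (fed, over 1.5 h) | 0.165 M (fed, over 1.5 h) | 0.165 M (fed, over 1.5 h) |
| protic impurity | 0.037 M | 0.0550 M | 0.0550 M |
| catalyst | 5.5 mM | 4.0 mM | 5.5 mM |
| temperature | −40 °C |  |  |
| remark | run made earlier; the fed solution adds 0.10 times the starting volume | at −15 °C throughout; the fed solution adds 0.10 times the starting volume | at −40 °C until 1.5 h, from then on at −15 °C; the fed solution adds 0.10 times the starting volume |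
| time |  | 6.0 h | 6.0 h |

- beta (time / min: product / %, substrate / %): 6.00: 0.2, 98.8; 20.0: 0.1, 96.8; 40.0: 0, 94.5; 50.0: 0.7, 92.4; 80.0: 2.0, 88.6; 90.0: 2.6, 87.7; 120: 4.8, 83.5

(readings scatter by 0.3 percentage points)

- charges are per starting volume, the dose included; the dosed solution carries all of it
- the numbers in the tables scatter with a standard deviation of 0.3 percentage points
- the earlier runs do not show what temperature does; that part of a forecast is a guess
- no earlier run changes the charge of catalyst; that part of a forecast is a guess
- no earlier run changes the charge of protic impurity; that part of a forecast is a guess

- the winner by amount of product, in percent of the substrate charged; "neither" if no more than 2 percentage points parts them (maple / larch / neither)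
- how much product is there at the end, in percent of the substrate charged: maple
- how much product is there at the end, in percent of the substrate charged: larch

In the beta run the substrate falls from the first reading and stands at 83.5 % at 120 min. Read as a first-order fall, that is a half-life of 7.69 h, and I freeze this pace. At that time the substrate lost exceeds the product found by 11.7 % of the charge, so I suppose an intermediate stands between them. The product curve has no sharp knee; it bends gently upward. During the steady feed I take the partner as growing roughly in proportion to time, and the intermediate too, so in my reckoning a product that needs both goes with the cube of time. Scaling the 2.0 % at 80.0 min back that way gives 0.250 % at 40.0 min, where the reading is 0 % with a scatter of 0.3 percentage points. So the flat start asks for no threshold, and I read from it no count of how much partner the impurity takes.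

I therefore assume the plain count, one partner per impurity. The level is then the spare partner, the partner charge less the impurity charge, as a fraction of the substrate charge. With partner at 150 % and impurity at 50.0 % of the substrate, it is 100 % for maple and larch alike. Catalyst and temperature do not enter it, so in my reckoning they change the pace. Guessing a 10-fold speed-up when warm, and a pace proportional to catalyst, maple's substrate half-life is 1.06 h, which gives 5.66 half-lives in 6.0 h. I commit to both flasks ending high, somewhat short of that level, with no clear winner.

The forecast differs from me in the count, taking the impurity as “consuming two partner each before any product forms”, and stands at 44 % for maple, 46 % for larch and neither.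

The flasks give 88.5 % in maple and 89.3 % in larch, so the answer is neither.

    substrate + catalyst → catalyst + intermediate (k = 0.00469 M⁻¹ s⁻¹, Ea = 56.0 kJ mol⁻¹)
    partner + catalyst + intermediate → catalyst + product (k = 0.163 M⁻² s⁻¹, Ea = 42.0 kJ mol⁻¹)
    partner + protic impurity → quenched reagent (k = 6.09 × 10⁻⁴ M⁻¹ s⁻¹, Ea = 55.0 kJ mol⁻¹)
    (constants at −40 °C)

Maple's product lies 11 points below its spare partner, and at 6.00 h it holds 11.3 % as intermediate. A neighbour of maple charged with 0.19 M of substrate has a spare partner of 57.9 % of that substrate, and there partner is the limiting reagent. That neighbour ends at 59.6 % product, with 0.081 % of its partner and 6.1 % of its protic impurity left.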